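The constants are invented; the rest is arithmetic.

Slowness is what I watch here: on Wednesday's charge the electrophile has a half-life of 0.62 d by step 1, yet the flasks stand for weeks.

- Wednesday's: electrophile 0.20 M; nucleophile 0.600 M; free base 0.240 M; protic impurity 0.0100 M; time 25 d
- Thursday's: electrophile 0.20 M; nucleophile 0.600 M; free base 0.240 M; protic impurity 0.0100 M; time 50 d

    electrophile + nucleophile → acid set free + target (k1 = 0.0013 M⁻¹ min⁻¹)
    nucleophile + acid set free ⇌ protonated nucleophile, settled at all times (K2 = 7400 M⁻¹)
    acid set free + free base ⇌ salt of the base, settled at all times (K3 = 11000 M⁻¹)
    target ⇌ isomer of the product (K4 = 24, k4 = 7.1 × 10⁻⁴ min⁻¹)
    free base + target → over-reaction product (k5 = 4.2 × 10⁻⁴ M⁻¹ min⁻¹)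
    electrophile + protic impurity → quenched substrate (k6 = 0.066 M⁻¹ min⁻¹)

1. which of these there is most of at the end, counted by the electrophile in it, Wednesday's (target / electrophile / over-reaction product / isomer of the product)
2. which of these there is most of at the end, counted by the electrophile in it, Thursday's (target / electrophile / over-reaction product / isomer of the product)
3. how much there is at the end of the one of these that leads, in percent of the electrophile charged: Wednesday's
4. how much there is at the end of the one of these that leads, in percent of the electrophile charged: Thursday's

The two columns differ in time alone, 25 d against 50 d, so what separates them is whatever still runs late. Read down a column, with the electrophile as limiting reagent: nucleophile 3.00 equivalents, free base 1.20, protic impurity 0.0500.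

So I write the electrophile's balance, as fractions of its charge. The impurity row comes first. At the charged electrophile the impurity's half-life is 0.0365 d, shorter than the electrophile's, so I book 5.00% as quenched substrate and keep 95.0%.

That remainder becomes target, which then splits. Isomerisation is faster than attack by free base, 7.04 to one at the charge, so I book 11.8% as lost early. The balance of step 4 then puts 79.9% in the isomer.

After that, target and isomer form one pool that leaks slowly. I let the acid divide roughly as the two bases bind it at the start, which by my estimate leaves 70.5% of the free base unbound, counting no loss of free base to step 5. My carried quantity is the leak constant, k5 times the free base standing, divided by one plus K4, a pseudo-first-order constant, here 0.00409 d⁻¹. I commit to the isomer leading, at 72.1% in Wednesday's flask and 65.1% in Thursday's.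

The forecast also names the isomer of the product for Wednesday's flask and for Thursday's, but stands higher than I do, at 75% and 70%. It speaks of “The slow leak to over-reaction product, fed by free base acting on the small target fraction”.

Wednesday's flask ends with the isomer of the product at 77.3% and Thursday's with the isomer of the product at 71.9%, so the forecast holds on all four marks. With the free base at the end of Wednesday's flask, 56% of its charge, the leak constant becomes 0.00325 d⁻¹; between the end of Wednesday's flask and the end of Thursday's the isomer falls at 0.00294 d⁻¹, a little less than that. For the neighbour of Thursday's charged with 0.96 M of free base, 72.8% of it unbound at the end, the leak constant is 0.0169 d⁻¹, and there the over-reaction product leads, with the isomer down to 34.1%.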